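Nobody can draw these flasks from their chain readings: north shows 2 % at 4.00 min and south-west 3 % at 3.00 min, single readings against a scatter of 1.5 percentage points, and north-east shows 13 % at 2.00 min.

| flask | free monomer | initiator | temperature | remark | time |
|---|---|---|---|---|---|
| north | 0.10 M | 5 mM | 70 °C | run made earlier |  |
| south-west | 0.40 M | 5 mM | 92 °C | run made earlier |  |
| north-east | 0.20 M | 7.5 mM | 70 °C | run made earlier |  |
| dawn | 0.20 M | 5.0 mM | 100 °C |  | 12 min |
| summer | 0.20 M | 5.0 mM | 60 °C |  | 12 min |
| midnight | 0.20 M | 5.0 mM |  | at 60 °C until 4.0 min, from then on at 100 °C | 12 min |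
| autumn | 0.20 M | 5.0 mM | 80 °C |  | 12 min |

- north (time / min: monomer in chains / %, free monomer / %): 2.00: 0, 62; 4.00: 2, 40; 8.00: 0, 14; 20.0: 0, 0; 40.0: 0, 3
- south-west (time / min: monomer in chains / %, free monomer / %): 1.33: 1, 8; 3.00: 3, 1; 4.00: 0, 3; 6.00: 0, 0; 8.00: 0, 1
- north-east (time / min: monomer in chains / %, free monomer / %): 2.00: 13, 49; 4.00: 9, 34; 8.00: 0, 17; 20.0: 1, 1; 40.0: 0, 0

(readings scatter by 1.5 percentage points)

- the numbers in the tables scatter by 1.5 percentage points (one standard deviation)

1. the flask that comes out highest in amount of monomer in chains, in percent of the free monomer charged, or "all alike" when all lie within 1.5 percentage points (dawn / summer / midnight / autumn / all alike)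
2. monomer in chains at the end, in percent of the free monomer charged, dawn
3. monomer in chains at the end, in percent of the free monomer charged, summer
4. monomer in chains at the end, in percent of the free monomer charged, midnight
5. monomer in chains at the end, in percent of the free monomer charged, autumn

So I freeze what is nearly constant, the fraction of free monomer lost per minute. In north, free monomer falls from 62 % at 2.00 min to 14 % at 8.00 min, a first-order constant k of 0.248 min⁻¹ at 70 °C. In south-west, 8 % left at 1.33 min gives 1.90 min⁻¹ at 92 °C.

I draw ln k straight against temperature, a rough step, and get 0.0983 min⁻¹ at 60 °C. I carry the half-life h of free monomer by this loss at 60 °C, 7.05 min.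

Now the curve. North, charged at 0.10 M, shows chains within scatter, and north-east's chain readings fall after free monomer reads 0.0980 M. I therefore read a floor near 0.10 M at 70 °C (the equilibrium monomer concentration) and keep it as a rough mark for the other temperatures, a guess, since it may shift with them. In summer this loss starts free monomer down at 0.0197 M min⁻¹, and by this loss alone a charge of 0.20 M halves after one h. Chains take free monomer too, so h is a rough clock, and I draw no turning point for the chains from it.

| flask | h | half-lives by the end |
|---|---|---|
| summer | 7.05 min | 1.70 |
| autumn | 1.11 min | 10.8 |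
| dawn | 0.174 min | 69.0 |
| midnight | 7.05 min, then 0.174 min | 46.5 |

Summer ends after fewer than 2 half-lives, so by this loss alone it still holds 0.0615 M of free monomer. Autumn, dawn and midnight count more half-lives than summer, and north-east's chain readings went from 13 % to 0 % within 6.00 min at 70 °C. So I commit to summer highest and to empty autumn, dawn and midnight flasks, but h gives me no height for summer.

The forecast says summer, with 18 % (7 % to 32 %) there, 0 % in dawn, 0 % in midnight and 0 % in autumn: “Only summer keeps monomer above its lower equilibrium level”. Its constant at 60 °C is 0.08/min against my 0.0983 min⁻¹.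

The simulation gives summer with 18.4 %, and 0 %, 0 % and 0 % in dawn, midnight and autumn.

    free monomer → uncatalysed product (k = 0.00150 s⁻¹, Ea = 98.0 kJ mol⁻¹)
    monomer in chains + living end → free monomer + living end, rate k2*[living end] as long as [monomer in chains] is above zero (k = 0.0150 s⁻¹, Ea = 100 kJ mol⁻¹)
    free monomer + initiator → living end + monomer in chains (k = 0.260 M⁻¹ s⁻¹, Ea = 54.0 kJ mol⁻¹)
    free monomer + living end → monomer in chains + living end, rate k4*[living end]*[free monomer] (k = 0.240 M⁻¹ s⁻¹, Ea = 63.0 kJ mol⁻¹)
    (constants at 60 °C)

In summer, chains are made 1.86 times as fast as they are used at 4.04 min, and that ratio stands at 0.835 at 12.0 min, so the turn from net making to net use lies between those times. The half-life of free monomer by passage into uncatalysed product is 7.7 min there, against my 7.05 min.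

Now take summer's recipe charged at 0.050 M, which is below the floor I read at 70 °C. Free monomer should then simply follow h, leaving 30.7 % at 12 min, with chains near nothing. That flask holds 34.5 % free monomer and 0.0153 % in chains.

The readings were computed for an exercise.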